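The target is a 6'→8 linked bis-epicatechin. Everything rests on disconnecting the C2–C1' bond of the upper flavan, which exploits the O1–C2(aryl)–C3(O) array of ring C: C2 is a carbinol carbon flanked by the C3 oxygen, so an aryl nucleophile can add to a C2 aldehyde under chelation by the C3 benzyl ether. The key step adds the ring B arylmagnesium, already carrying the lower epicatechin (chiral pool) at C6', to an (R)-α-benzyloxy aldehyde bearing a 2-fluoro-4,6-bis(benzyloxy)phenyl ring A, forming C2–C1' and setting C2. Fluoride displacement then closes ring C with retention (2,3-cis), and hydrogenolysis unmasks all ten hydroxyls.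

Key step: step 11

Assumption: the biaryl axis between C6' of ring B and C8 of the lower ring A carries no descriptor in the target and is treated as not configurationally fixed; rotamers are carried through together. Flavan numbering is used; "upper" is the unit whose ring B carries the biaryl bond, "lower" the unit joined through C8.

Step 1
Reactants: 1 (−)-epicatechin
Product: 2 5,7,3',4'-tetra-O-benzyl-(−)-epicatechin
Conditions: BnBr, K2CO3, DMF, 0 °C → rt, under argon
Reagents that add atoms: benzyl bromide, BrCc1ccccc1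
Why: Williamson etherification in which K2CO3 deprotonates only the four phenols, so the secondary 3-OH stays free and both stereocentres are untouched.

Step 2
Reactants: 2 5,7,3',4'-tetra-O-benzyl-(−)-epicatechin
Product: 3 8-bromo-5,7,3',4'-tetra-O-benzyl-(−)-epicatechin
Conditions: NBS, CH2Cl2, −78 °C → rt
Reagents that add atoms: N-bromosuccinimide, O=C1CCC(=O)N1Br
Why: Electrophilic aromatic bromination of the most electron-rich arene (ring A) at C8, which lies between O1 and the 7-benzyloxy group and is the more accessible of its two free positions.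

Step 3
Reactants: 3 8-bromo-5,7,3',4'-tetra-O-benzyl-(−)-epicatechin
Product: 4 8-bromo-3,5,7,3',4'-penta-O-benzyl-(−)-epicatechin
Conditions: NaH, BnBr, n-Bu4NI (cat.), DMF, 0 °C → rt
Reagents that add atoms: benzyl bromide, BrCc1ccccc1
Why: Williamson etherification of the secondary alkoxide removes the only acidic proton before the organometallic steps, with a group that leaves in the final hydrogenolysis.

Step 4
Reactants: 5 1,2-bis(benzyloxy)-4-bromobenzene
Product: 6 1,2-bis(benzyloxy)-4-bromo-5-iodobenzene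
Conditions: NIS, CF3CO2H (cat.), MeCN, rt
Reagents that add atoms: N-iodosuccinimide, O=C1CCC(=O)N1I
Why: Electrophilic aromatic iodination goes para to a benzyloxy group at the free position next to bromine, giving a dihalide whose C–I bond reacts first in cross-coupling.

Step 5
Reactants: 4 8-bromo-3,5,7,3',4'-penta-O-benzyl-(−)-epicatechin; 6 1,2-bis(benzyloxy)-4-bromo-5-iodobenzene
Product: 9 8-[4,5-bis(benzyloxy)-2-bromophenyl]-3,5,7,3',4'-penta-O-benzyl-(−)-epicatechin, via C8 aryllithium 7 (not isolated), via C8 arylzinc chloride 8 (not isolated)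
Conditions: n-BuLi, THF, −78 °C; ZnCl2, −78 °C → rt; then 6, Pd2(dba)3 (cat.), SPhos, THF, 50 °C
Reagents that add atoms: none
Why: Negishi coupling in which bromine–lithium exchange at C8, transmetalation to zinc and oxidative addition of zerovalent palladium to the C–I bond (much faster than to C–Br) build the hindered biaryl bond and keep the bromide for step 11.

Step 6
Reactants: 10 1,3,5-trifluorobenzene
Product: 11 1,3-bis(benzyloxy)-5-fluorobenzene
Conditions: BnOH (2.1 equiv), NaH, NMP, 0 → 100 °C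
Reagents that add atoms: benzyl alcohol, OCc1ccccc1
Why: Twofold nucleophilic aromatic substitution of fluoride by benzyloxide, each alkoxy group slowing the next substitution so that the reaction can be held at the bis-ether.

Step 7
Reactants: 11 1,3-bis(benzyloxy)-5-fluorobenzene; 12 (R)-trityl glycidyl ether
Product: 14 (R)-1-[2,4-bis(benzyloxy)-6-fluorophenyl]-3-(trityloxy)propan-2-ol, via fluoroaryllithium 13 (not isolated)
Conditions: n-BuLi, THF, −78 °C; then 12, BF3·OEt2, −78 °C
Reagents that add atoms: none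
Why: Directed ortho-lithiation at the C–H flanked by fluorine and benzyloxy (two equivalent sites), then BF3-promoted epoxide opening at the terminal carbon at −78 °C, below the temperature at which the ortho-fluoroaryllithium loses LiF, so the stereocentre of 12 is untouched and becomes C3 of the upper flavan.

Step 8
Reactants: 14 (R)-1-[2,4-bis(benzyloxy)-6-fluorophenyl]-3-(trityloxy)propan-2-ol
Product: 15 1,5-bis(benzyloxy)-2-[(R)-2-(benzyloxy)-3-(trityloxy)propyl]-3-fluorobenzene
Conditions: NaH, BnBr, n-Bu4NI (cat.), THF, 0 °C → rt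
Reagents that add atoms: benzyl bromide, BrCc1ccccc1
Why: Williamson etherification, in which alkylation by benzyl bromide at 0 °C is much faster than attack of the alkoxide on the unactivated C–F bond and the trityl ether cannot migrate.

Step 9
Reactants: 15 1,5-bis(benzyloxy)-2-[(R)-2-(benzyloxy)-3-(trityloxy)propyl]-3-fluorobenzene
Product: 16 (R)-2-(benzyloxy)-3-[2,4-bis(benzyloxy)-6-fluorophenyl]propan-1-ol
Conditions: p-TsOH·H2O (cat.), MeOH/CH2Cl2, rt
Reagents that add atoms: none
Why: Acid-catalysed solvolysis of the trityl ether through the trityl cation, which methanol captures, while benzyl ethers and the aryl fluoride are inert.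

Step 10
Reactants: 16 (R)-2-(benzyloxy)-3-[2,4-bis(benzyloxy)-6-fluorophenyl]propan-1-ol
Product: 17 (R)-2-(benzyloxy)-3-[2,4-bis(benzyloxy)-6-fluorophenyl]propanal
Conditions: Dess–Martin periodinane, NaHCO3, CH2Cl2, 0 °C → rt; used at once
Reagents that add atoms: none
Why: Dess–Martin oxidation under buffered, non-basic conditions should give the α-benzyloxy aldehyde without epimerisation.

Step 11
Reactants: 9 8-[4,5-bis(benzyloxy)-2-bromophenyl]-3,5,7,3',4'-penta-O-benzyl-(−)-epicatechin; 17 (R)-2-(benzyloxy)-3-[2,4-bis(benzyloxy)-6-fluorophenyl]propanal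
Product: 20 (1R,2R)-2-(benzyloxy)-1-{4,5-bis(benzyloxy)-2-[3,5,7,3',4'-penta-O-benzylepicatechin-8-yl]phenyl}-3-[2,4-bis(benzyloxy)-6-fluorophenyl]propan-1-ol, via biaryllithium 18 (not isolated), via biarylmagnesium bromide 19 (not isolated)
Conditions: n-BuLi, THF, −78 °C; MgBr2·OEt2, −78 °C; then 17 premixed with MgBr2·OEt2 in CH2Cl2, −78 → −40 °C; H2O
Reagents that add atoms: none
Why: Bromine–lithium exchange on 9 and transmetalation give arylmagnesium 19, while MgBr2 ties the carbonyl oxygen and the α-benzyloxy oxygen of 17 into a five-membered chelate (Cram chelate model). The aryl group adds to the carbonyl carbon from the chelate face that carries the α-hydrogen, away from the CH2-aryl group, which forms the C2–C1' bond and should give the syn (1R,2R) carbinol. The closest known reaction type is the chelation-controlled addition of Grignard reagents to α-alkoxy aldehydes. No ring is closed here; the new stereocentre (C2 of the upper flavan) is controlled by the existing C3 stereocentre through the chelate (1,2-induction). The step needs chelate over open Felkin–Anh addition, secured by the chelating benzyl ether, excess MgBr2 and weakly coordinating CH2Cl2, and addition over enolisation, secured by −78 °C and the low basicity of the magnesium reagent; the aryl fluoride is inert to it.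

Step 12
Reactants: 20 (1R,2R)-2-(benzyloxy)-1-{4,5-bis(benzyloxy)-2-[3,5,7,3',4'-penta-O-benzylepicatechin-8-yl]phenyl}-3-[2,4-bis(benzyloxy)-6-fluorophenyl]propan-1-ol
Product: 21 deca-O-benzyl derivative of the target [(2R,3R)-3,5,7-tris(benzyloxy)-2-{4,5-bis(benzyloxy)-2-[3,5,7,3',4'-penta-O-benzylepicatechin-8-yl]phenyl}chromane]
Conditions: KH, 18-crown-6, THF/DMF, 0 → 50 °C
Reagents that add atoms: none
Why: Intramolecular nucleophilic aromatic substitution (6-exo) in which the potassium alkoxide displaces the ortho fluoride of ring A, not deactivated by the two meta benzyloxy groups, closing ring C through the O1–C8a bond so that C2 keeps its configuration and the 2,3-cis relationship results.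

Step 13
Reactants: 21 deca-O-benzyl derivative of the target
Product: 22 target, (2R,3R)-2-{2-[(2R,3R)-2-(3,4-dihydroxyphenyl)-3,5,7-trihydroxychroman-8-yl]-4,5-dihydroxyphenyl}chromane-3,5,7-triol
Conditions: H2 (1 atm), Pd(OH)2/C, THF/MeOH/H2O, rt; work-up under argon
Reagents that add atoms: none
Why: Hydrogenolysis of the eight aryl and two alkyl benzyl ethers under neutral conditions should leave the C2–O1 benzylic ether bonds of both flavans and all four stereocentres intact.

Compound list
1 | (−)-epicatechin | Oc1cc(O)c2c(c1)O[C@H](c1ccc(O)c(O)c1)[C@H](O)C2 | starting material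
2 | 5,7,3',4'-tetra-O-benzyl-(−)-epicatechin | c1c(OCc9ccccc9)cc(OCc9ccccc9)c3c1O[C@H](c5ccc(OCc9ccccc9)c(OCc9ccccc9)c5)[C@H](O)C3 | intermediate
3 | 8-bromo-5,7,3',4'-tetra-O-benzyl-(−)-epicatechin | Brc1c(OCc9ccccc9)cc(OCc9ccccc9)c3c1O[C@H](c5ccc(OCc9ccccc9)c(OCc9ccccc9)c5)[C@H](O)C3 | intermediate
4 | 8-bromo-3,5,7,3',4'-penta-O-benzyl-(−)-epicatechin | Brc1c(OCc9ccccc9)cc(OCc9ccccc9)c3c1O[C@H](c5ccc(OCc9ccccc9)c(OCc9ccccc9)c5)[C@H](OCc9ccccc9)C3 | intermediate
5 | 1,2-bis(benzyloxy)-4-bromobenzene | Brc1ccc(OCc9ccccc9)c(OCc9ccccc9)c1 | starting material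
6 | 1,2-bis(benzyloxy)-4-bromo-5-iodobenzene | Brc1cc(OCc9ccccc9)c(OCc9ccccc9)cc1I | intermediate
7 | 8-lithio-3,5,7,3',4'-penta-O-benzylepicatechin | [Li]c1c(OCc9ccccc9)cc(OCc9ccccc9)c3c1O[C@H](c5ccc(OCc9ccccc9)c(OCc9ccccc9)c5)[C@H](OCc9ccccc9)C3 | intermediate (not isolated)
8 | (3,5,7,3',4'-penta-O-benzylepicatechin-8-yl)zinc chloride | Cl[Zn]c1c(OCc9ccccc9)cc(OCc9ccccc9)c3c1O[C@H](c5ccc(OCc9ccccc9)c(OCc9ccccc9)c5)[C@H](OCc9ccccc9)C3 | intermediate (not isolated)
9 | 8-[4,5-bis(benzyloxy)-2-bromophenyl]-3,5,7,3',4'-penta-O-benzyl-(−)-epicatechin | Brc1cc(OCc9ccccc9)c(OCc9ccccc9)cc1-c4c(OCc9ccccc9)cc(OCc9ccccc9)c3c4O[C@H](c5ccc(OCc9ccccc9)c(OCc9ccccc9)c5)[C@H](OCc9ccccc9)C3 | intermediate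
10 | 1,3,5-trifluorobenzene | Fc1cc(F)cc(F)c1 | starting material
11 | 1,3-bis(benzyloxy)-5-fluorobenzene | Fc1cc(OCc9ccccc9)cc(OCc9ccccc9)c1 | intermediate
12 | (R)-trityl glycidyl ether | C1O[C@H]1COC(c2ccccc2)(c2ccccc2)c2ccccc2 | starting material
13 | 2,4-bis(benzyloxy)-6-fluorophenyllithium | [Li]c1c(F)cc(OCc9ccccc9)cc1OCc9ccccc9 | intermediate (not isolated)
14 | (R)-1-[2,4-bis(benzyloxy)-6-fluorophenyl]-3-(trityloxy)propan-2-ol | O[C@H](Cc1c(F)cc(OCc9ccccc9)cc1OCc9ccccc9)COC(c2ccccc2)(c2ccccc2)c2ccccc2 | intermediate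
15 | 1,5-bis(benzyloxy)-2-[(R)-2-(benzyloxy)-3-(trityloxy)propyl]-3-fluorobenzene | C(c9ccccc9)O[C@H](Cc1c(F)cc(OCc9ccccc9)cc1OCc9ccccc9)COC(c2ccccc2)(c2ccccc2)c2ccccc2 | intermediate
16 | (R)-2-(benzyloxy)-3-[2,4-bis(benzyloxy)-6-fluorophenyl]propan-1-ol | C(c9ccccc9)O[C@H](Cc1c(F)cc(OCc9ccccc9)cc1OCc9ccccc9)CO | intermediate
17 | (R)-2-(benzyloxy)-3-[2,4-bis(benzyloxy)-6-fluorophenyl]propanal | C(c9ccccc9)O[C@H](Cc1c(F)cc(OCc9ccccc9)cc1OCc9ccccc9)C=O | intermediate
18 | biaryllithium (lithium in place of the bromine of 9) | [Li]c1cc(OCc9ccccc9)c(OCc9ccccc9)cc1-c4c(OCc9ccccc9)cc(OCc9ccccc9)c3c4O[C@H](c5ccc(OCc9ccccc9)c(OCc9ccccc9)c5)[C@H](OCc9ccccc9)C3 | intermediate (not isolated)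
19 | biarylmagnesium bromide (MgBr in place of the bromine of 9) | Br[Mg]c1cc(OCc9ccccc9)c(OCc9ccccc9)cc1-c4c(OCc9ccccc9)cc(OCc9ccccc9)c3c4O[C@H](c5ccc(OCc9ccccc9)c(OCc9ccccc9)c5)[C@H](OCc9ccccc9)C3 | intermediate (not isolated)
20 | (1R,2R)-2-(benzyloxy)-1-{4,5-bis(benzyloxy)-2-[3,5,7,3',4'-penta-O-benzylepicatechin-8-yl]phenyl}-3-[2,4-bis(benzyloxy)-6-fluorophenyl]propan-1-ol | O[C@H](c1cc(OCc9ccccc9)c(OCc9ccccc9)cc1-c4c(OCc9ccccc9)cc(OCc9ccccc9)c3c4O[C@H](c5ccc(OCc9ccccc9)c(OCc9ccccc9)c5)[C@H](OCc9ccccc9)C3)[C@H](OCc9ccccc9)Cc1c(F)cc(OCc9ccccc9)cc1OCc9ccccc9 | intermediate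
21 | deca-O-benzyl derivative of the target | O(Cc9ccccc9)c1cc(OCc9ccccc9)c2c(c1)O[C@H](c1cc(OCc9ccccc9)c(OCc9ccccc9)cc1-c4c(OCc9ccccc9)cc(OCc9ccccc9)c3c4O[C@H](c5ccc(OCc9ccccc9)c(OCc9ccccc9)c5)[C@H](OCc9ccccc9)C3)[C@H](OCc9ccccc9)C2 | intermediate
22 | target, 6'→8 linked bis-(−)-epicatechin | Oc1cc(O)c2c(c1)O[C@H](c1cc(O)c(O)cc1-c1c(O)cc(O)c3c1O[C@H](c1ccc(O)c(O)c1)[C@H](O)C3)[C@H](O)C2 | target

Total step count: 13.
Longest linear sequence: 8 steps (steps 6, 7, 8, 9, 10, 11, 12, 13, from 1,3,5-trifluorobenzene).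

Steps most likely to fail

Step 11. What may go wrong: erosion of facial selectivity, with open Felkin–Anh addition competing with the magnesium chelate because of the ortho-aryl bulk of the nucleophile, or enolisation of the aldehyde. Fallback: set out from 9 and 17 and give up selectivity in the addition. Aryllithium 18 is added directly to 17 in THF at −78 °C to give 20 mixed with its C1 epimer, the (1S,2R)-carbinol F1. The mixture is oxidised (Dess–Martin periodinane, NaHCO3, CH2Cl2) to the single aryl ketone F2. F2 is then reduced under reagent control by Corey–Bakshi–Shibata reduction ((R)-2-methyl-CBS-oxazaborolidine, BH3·SMe2, THF, −20 °C, the biaryl taken as the large group), which should return 20.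

Step 12. What may go wrong: the alkoxide fails to displace fluoride from the electron-rich ring before base-induced decomposition sets in. Fallback: from 20, change the mechanism from addition–elimination to elimination–addition. LiTMP (3 equiv) in THF at −78 → 0 °C should remove the hydroxyl proton and the ring A proton flanked by fluorine and benzyloxy (C8 of the future chroman) to give the dilithio species F3. F3 loses lithium fluoride to the aryne alkoxide F4. The tethered alkoxide adds to the aryne carbon remote from the benzyloxy group (6-exo, the regiochemistry a 3-alkoxyaryne favours) to give the 8-lithiated flavan F5, and aqueous quench returns 21 with C2 untouched.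

Step 5. What may go wrong: slow transmetalation or reductive elimination at the doubly ortho-substituted C8 centre, so that protodemetalation takes over, or loss of the iodine-over-bromine preference leading to oligomers. Fallback: a transition-metal-free aryne coupling from 4 and 5. Compound 5 is brominated (NBS, MeCN) to 1,2-bis(benzyloxy)-4,5-dibromobenzene F6. Aryllithium 7 (from 4, n-BuLi, THF, −78 °C) is treated with F6 and warmed to rt. Bromine–lithium exchange gives 4,5-bis(benzyloxy)-2-bromophenyllithium F7, which sheds lithium bromide to the symmetrical 4,5-bis(benzyloxy)benzyne F8. Aryllithium 7 adds to F8 to give biaryllithium 18, which takes bromine from F6 to deliver 9 and regenerate F7 as chain carrier.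

Further compounds
F1 | step 11 | (1S,2R)-epimer of 20 | O[C@@H](c1cc(OCc9ccccc9)c(OCc9ccccc9)cc1-c4c(OCc9ccccc9)cc(OCc9ccccc9)c3c4O[C@H](c5ccc(OCc9ccccc9)c(OCc9ccccc9)c5)[C@H](OCc9ccccc9)C3)[C@H](OCc9ccccc9)Cc1c(F)cc(OCc9ccccc9)cc1OCc9ccccc9
F2 | step 11 | (R)-2-(benzyloxy)-1-{4,5-bis(benzyloxy)-2-[3,5,7,3',4'-penta-O-benzylepicatechin-8-yl]phenyl}-3-[2,4-bis(benzyloxy)-6-fluorophenyl]propan-1-one | O=C(c1cc(OCc9ccccc9)c(OCc9ccccc9)cc1-c4c(OCc9ccccc9)cc(OCc9ccccc9)c3c4O[C@H](c5ccc(OCc9ccccc9)c(OCc9ccccc9)c5)[C@H](OCc9ccccc9)C3)[C@H](OCc9ccccc9)Cc1c(F)cc(OCc9ccccc9)cc1OCc9ccccc9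
F3 | step 12 | lithium alkoxide of 20 lithiated at the ring A carbon between fluorine and benzyloxy | [Li]O[C@H](c1cc(OCc9ccccc9)c(OCc9ccccc9)cc1-c4c(OCc9ccccc9)cc(OCc9ccccc9)c3c4O[C@H](c5ccc(OCc9ccccc9)c(OCc9ccccc9)c5)[C@H](OCc9ccccc9)C3)[C@H](OCc9ccccc9)Cc1c(F)c([Li])c(OCc9ccccc9)cc1OCc9ccccc9
F4 | step 12 | aryne lithium alkoxide formed from F3 | [Li]O[C@H](c1cc(OCc9ccccc9)c(OCc9ccccc9)cc1-c4c(OCc9ccccc9)cc(OCc9ccccc9)c3c4O[C@H](c5ccc(OCc9ccccc9)c(OCc9ccccc9)c5)[C@H](OCc9ccccc9)C3)[C@H](OCc9ccccc9)CC1=C(OCc9ccccc9)C=C(OCc9ccccc9)C#C1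
F5 | step 12 | 8-lithio derivative of 21 (upper ring A) | O(Cc9ccccc9)c1cc(OCc9ccccc9)c2c(c1[Li])O[C@H](c1cc(OCc9ccccc9)c(OCc9ccccc9)cc1-c4c(OCc9ccccc9)cc(OCc9ccccc9)c3c4O[C@H](c5ccc(OCc9ccccc9)c(OCc9ccccc9)c5)[C@H](OCc9ccccc9)C3)[C@H](OCc9ccccc9)C2
F6 | step 5 | 1,2-bis(benzyloxy)-4,5-dibromobenzene | Brc1cc(OCc9ccccc9)c(OCc9ccccc9)cc1Br
F7 | step 5 | 4,5-bis(benzyloxy)-2-bromophenyllithium | [Li]c1cc(OCc9ccccc9)c(OCc9ccccc9)cc1Br
F8 | step 5 | 4,5-bis(benzyloxy)benzyne | C1#CC=C(OCc9ccccc9)C(OCc9ccccc9)=C1
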